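**Minutes of the meeting on the four flasks**

The meeting started from a neighbour, a grey flask read early at 40 h, and turned to what the four full runs would keep.

| flask | left-handed substrate | partner | precatalyst | right-handed substrate | time | remark | temperature |
|---|---|---|---|---|---|---|---|
| violet | 20 mM | 40.0 mM | 50 µM | 20 mM | 4.0 d | at 85 °C until 30 h, from then on at 115 °C |  |
| green | 20 mM | 40.0 mM | 50 µM | 20 mM | 4.0 d |  | 115 °C |
| grey | 20 mM | 40.0 mM | 50 µM | 20 mM | 4.0 d |  | 85 °C |
| ochre | 20 mM | 40.0 mM | 50 µM | 20 mM | 4.0 d |  | 100 °C |

- the flask with the highest excess of left-handed product over right-handed product ("all alike" if they lie within 1.5 percentage points) (violet / green / grey / ochre / all alike)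
- excess of left-handed product over right-handed product at the end, violet
- excess of left-handed product over right-handed product at the end, green
- excess of left-handed product over right-handed product at the end, grey
- excess of left-handed product over right-handed product at the end, ochre

- catalyst is single-handed; left-handed substrate and right-handed substrate are mirror images of each other, charged as a racemate, each of them at the stated concentration
- two of one species on the left: rate k times its square, two consumed each time
- all constants are for 100 °C and move with temperature by the activation energies
- an excess is the difference of the two amounts in percent of their sum
- an excess is below zero if the other one leads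

    partner + catalyst + left-handed substrate → catalyst + left-handed product (k1 = 86 /M²/min, Ea1 = 51.0 kJ/mol)
    partner + catalyst + right-handed substrate → catalyst + right-handed product (k2 = 37 /M²/min, Ea2 = 39.0 kJ/mol)
    2 partner → self-condensation product (k3 = 5.3 × 10⁻⁴ /M/min, Ea3 = 78.0 kJ/mol)
    left-handed product ⇌ right-handed product (k4 = 4.4 × 10⁻⁴ /min, Ea4 = 114 kJ/mol)
    partner + precatalyst → catalyst + spent reagent (k5 = 0.0032 /M/min, Ea5 = 94.0 kJ/mol)
    (constants at 100 °C)

I argued for one quantity. Left-handed and right-handed product turn into each other, and their excess fades at twice the one-way racemisation constant. At 85 °C, in grey, the inverse of that fading rate is 3.68 d: this is the memory time, the relaxation time of the pair, in which an excess left to itself falls by a factor e. It shrinks to 0.789 d in ochre and 0.191 d in green.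

I then took fresh product. Its excess follows from the selectivity factor s, the left-handed constant over the right-handed one, as (s − 1)/(s + 1), with the substrates held at their racemic start. Green has the higher factor, 2.70 against 1.98 in grey. So fresh excess is 45.9 % in green and 32.9 % in grey.

I also reckoned how the catalyst appears. With [partner] at 40.0 mM, precatalyst turns over in 19.3 d in grey, longer than the 4.0 d run. So I took catalyst in grey to climb nearly in a straight line, and the rate of making with it. In green that time is 1.68 d, shorter than the run, so the line bends there and I trusted green less.

For a straight-line rise, the share of fresh excess kept is 2(a − 1 + exp(−a))/(a·a), where a is the time over the memory time. That gave me 23.6 % for grey, 12.6 % for ochre and 4.17 % for green. In violet, hardly any of the cold excess outlives the hot stretch, so I counted that stretch by itself and got 5.93 %. My choice was grey.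

The forecast also named grey, saying that “much of the kinetic preference survives” there. It gave grey 23 % (20 % to 26 %), ochre 9.7 % (8 % to 11.5 %), violet 2.4 % (1.8 % to 3.2 %) and green 1.2 % (0.8 % to 1.7 %). My ochre figure stood higher than the forecast's. So did my green figure and my violet figure.

**The result**

The flasks gave grey on top, with grey 22.7 %, ochre 9.15 %, violet 2.39 % and green 1.15 %. Each stands inside the forecast's range.

In grey, half of the turnover of the step making left-handed product up to the end was done by 2.73 d, so half of what that step made is younger than 1.27 d, which is less than the memory time of 3.68 d. Grey reads 22.7 % at the end of the run and 0.610 % after 40.0 d.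

For the neighbour, grey read at 40 h, the same memory time gives a = 0.453 and an excess of 28.4 %. That flask gave 28.2 %.

All constants belong to no real substance, and the outcome is calculated.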